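The runs are simulated from invented constants, and the scatter is random.

Product is the thing to watch in this run, and the useful way to watch it is against the coupling partner charged, not against the substrate. Friday's flask, the one asked about, and Tuesday's flask look nearly the same: substrate, free catalyst and temperature match, and Friday's has twice the [coupling partner].

common to all: substrate 1.5 M; free catalyst 81 mM; temperature 35 °C
- Friday's: coupling partner 1.2 M; the very flask that is asked about, followed so far
- Tuesday's: coupling partner 0.60 M; run made earlier
- flask: coupling partner 1.20 M; time 25 h

| run | time / h | product / % | substrate / % |
|---|---|---|---|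
| Friday's | 4.00 | 35 | 65 |
| Friday's | 8.00 | 55 | 51 |
| Friday's | 12.0 | 56 | 43 |
| Friday's | 15.0 | 59 | 40 |
| Tuesday's | 3.00 | 16 | 84 |
| Tuesday's | 6.00 | 25 | 74 |
| Tuesday's | 10.0 | 31 | 72 |
| Tuesday's | 12.0 | 30 | 71 |

(readings scatter by 1.5 percentage points)

1. product, in percent of the substrate first charged, at 25 h
2. what to do for the largest gain in product; "none" if nothing gains more than 2 percentage points (birch / ash / larch / alder / none)
3. product present, with what was taken out counted in, in percent of the substrate first charged, after ash
4. product present, with what was taken out counted in, in percent of the substrate first charged, after alder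

- birch: at 25 h raise the temperature by 10 K, then wait 25 h
- ash: at 25 h add free catalyst, 50.0 % of the amount charged, then wait 25 h
- larch: change nothing and wait 25 h more
- alder: at 25 h take out 90 % of the product then present, then wait 25 h

- what is taken out of product is counted as made
- additions bring no volume worth counting
- the earlier runs do not show what temperature does; that part of a forecast is a guess

We replace the late end of each curve by the mean of its last two readings and divide by the partner charged. This gives the partner yield, the moles of product per mole of coupling partner charged. Friday's flask reads 0.719 and Tuesday's 0.763. They differ by 0.0440, and a scatter of 1.5 percentage points on a reading is multiplied by 2.50 in Tuesday's yield and by 1.25 in Friday's, so we treat them as one number. Substrate is not short in either flask, with 40 % left at Friday's last reading and 71 % at Tuesday's. Friday's [substrate] exceeds its [coupling partner], so, taking one coupling partner per product, the partner is the limiting reagent and Friday's ceiling is 80.0 %. About a quarter of the partner charged is not in product at those readings, and no reading says where it stands.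

Friday's readings still creep, by 4 points in 7.00 h. Our own reckoning holds that mean slope to 25 h and gives 64.7 %, a yield of 0.809. The error is plain: the slope rests on two readings with a scatter of 1.5 points each, stretched 1.43 times, and a curve that bends further lands lower. The forecast says 63 % (59 % to 67 %), 1.7 points under our figure. It picks ash, with 71 % after ash and 66 % after alder: “This points to a dying catalyst, not product inhibition.”

Friday's flask gives 66.0 %, a yield of 0.825 against the 0.719 read earlier, and Tuesday's recipe held to the same time gives 34.1 %, a yield of 0.853. The best choice is birch, gaining 13 points. Ash reaches 74.7 %, and alder reaches 73.9 %, gaining 7.9 points, the same as waiting.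

    coupling partner + free catalyst → catalyst intermediate A (k = 3.70 M⁻¹ h⁻¹, Ea = 75.0 kJ mol⁻¹)
    substrate + catalyst intermediate A → catalyst intermediate B (k = 4.80 M⁻¹ h⁻¹, Ea = 51.0 kJ mol⁻¹)
    catalyst intermediate B → free catalyst + product (k = 410 h⁻¹, Ea = 74.0 kJ mol⁻¹)
    coupling partner ⇌ dormant form (K = 1.90, k = 0.100 h⁻¹, Ea = 101 kJ mol⁻¹, ΔH = −27.0 kJ mol⁻¹)
    substrate + catalyst intermediate A → spent catalyst (k = 0.0440 M⁻¹ h⁻¹, Ea = 89.0 kJ mol⁻¹)
    (constants at 35 °C)

At the start, coupling partner goes to catalyst intermediate A 3.0 times as fast as it goes to dormant form, counting the forward step of that loss by itself, and at 25.0 h the ratio is 2.5. At that time free [coupling partner] is 2.35 % of its charge, while the dormant form holds 0.170 M.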